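All runs were computed on assumed constants; scatter was added.

At early times the ratio of the pace of the left-handed product to that of the right-handed product is the quantity worth carrying. Call the fractions of left-handed and right-handed substrate still present x_L and x_R, and the left-handed and right-handed products P and Q. The excess is e = (P − Q)/(P + Q).

| flask | left-handed substrate | right-handed substrate | coupling partner | precatalyst | temperature | remark | time |
|---|---|---|---|---|---|---|---|
| birch | 0.070 M | 0.070 M | 0.030 M | 1.1 mM | 105 °C | run made earlier |  |
| maple | 0.11 M | 0.11 M | 0.030 M | 1.1 mM | 138 °C | run made earlier |  |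
| elm | 0.050 M | 0.050 M | 0.030 M | 1.7 mM | 105 °C | run made earlier |  |
| north | 0.050 M | 0.050 M | 0.0300 M | 1.1 mM | 90 °C |  | 20 min |
| north-east | 0.050 M | 0.050 M | 0.0300 M | 1.1 mM | 150 °C |  | 20 min |
| east | 0.050 M | 0.050 M | 0.0300 M | 1.1 mM |  | at 90 °C until 6.0 min, from then on at 150 °C | 20 min |
| south-east | 0.050 M | 0.050 M | 0.0300 M | 1.1 mM | 120 °C |  | 20 min |

| run | time / min | left-handed product / % | right-handed product / % |
|---|---|---|---|
| birch | 1.00 | 2.0 | 0.9 |
| birch | 2.00 | 4.4 | 2.9 |
| birch | 5.00 | 9.5 | 5.9 |
| birch | 12.0 | 13.0 | 6.7 |
| maple | 0.200 | 1.7 | 1.6 |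
| maple | 0.333 | 3.9 | 4.0 |
| maple | 1.00 | 7.2 | 4.7 |
| maple | 2.50 | 7.4 | 6.8 |
| elm | 3.00 | 10.9 | 6.3 |
| elm | 6.00 | 14.1 | 9.2 |
| elm | 10.0 | 18.4 | 11.1 |
| elm | 12.0 | 16.9 | 8.9 |

(readings scatter by 1 percentage point)

- catalyst is single-handed; left-handed substrate and right-handed substrate are mirror images of each other, charged as a racemate, each of them at the stated concentration
- the numbers in the tables scatter with a standard deviation of 1 percentage point
- steps that have been proposed: coupling partner + catalyst + left-handed substrate -> catalyst + left-handed product; coupling partner + catalyst + right-handed substrate -> catalyst + right-handed product; 2 catalyst <-> resting dimer; precatalyst <-> catalyst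
- an excess is below zero if the other one leads

- which flask leads in excess of left-handed product over right-handed product ("all alike" within 1.5 percentage points) (north / north-east / east / south-east / all alike)
- excess of left-handed product over right-handed product at the end, north
- excess of left-handed product over right-handed product at the end, north-east
- excess of left-handed product over right-handed product at the end, east
- excess of left-handed product over right-handed product at the end, south-east

1. **Time and precatalyst.** Both proposed coupling steps contain the catalyst and the coupling partner, so dividing one rate by the other cancels them, and time with them. What remains is the selectivity factor s = ln x_L / ln x_R. By hand, then, neither time nor catalyst charge should move s. The summed readings agree: P/Q is 1.76 in birch and 1.70 in elm, with 1.1 mM and 1.7 mM of precatalyst. Their geometric mean is 1.73 at 105 °C.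

2. **Temperature.** By hand, heat should bring s towards 1. Maple reads 1.18 at 138 °C. Drawing ln s straight through both readings gives the selectivity factor at 90 °C, s₉₀-flask value 2.06, then 1.45 at 120 °C and 1.03 at 150 °C.

3. **Coupling partner.** Its 0.0300 M stands below the 0.100 M of substrate together, so it is the limiting reagent and caps conversion c at 30.0%. Depletion of the faster substrate discounts the starting excess (s − 1)/(s + 1) by roughly D = ((1 − c)/c)·ln(1/(1 − c)), here 0.832.

4. **Reckoning.** With the partner used up, north gives 28.8%, south-east 15.4% and north-east 1.16%. East, changed at 6.0 min, should fall between north and north-east.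

The forecast names north as leader with 6.7%, 0.8%, 3% and 4.4% for north, north-east, east and south-east, starting from this: “Coupling partner is limiting”.

north leads: north gives 23.9%, north-east 8.23%, east 13.8% and south-east 15.4%. At 20.0 min north holds 66% of its left-handed substrate and 79% of its right-handed substrate, so the logarithm ratio is 1.77, below the carried 2.06.

    coupling partner + catalyst + left-handed substrate → catalyst + left-handed product (k = 71.0 M⁻² s⁻¹, Ea = 42.0 kJ mol⁻¹)
    coupling partner + catalyst + right-handed substrate → catalyst + right-handed product (k = 40.0 M⁻² s⁻¹, Ea = 50.0 kJ mol⁻¹)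
    2 catalyst ⇌ resting dimer, settled at all times (K = 480 M⁻¹, ΔH = 19.0 kJ mol⁻¹)
    precatalyst ⇌ catalyst (K = 11.0, k = 0.00260 s⁻¹, Ea = 94.0 kJ mol⁻¹, ΔH = −10.0 kJ mol⁻¹)
    (constants at 90 °C)

East read at 5.0 min, still at 90 °C, has c = 9.90%, so the carried 2.06 gives 32.9%. The flask gives 26.6%.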